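Ring B is cut at C6–C7 and C8–C9, the bonds flanking the C7=C8 olefin (labdane locants). C7 and C8 then come from (E)-1-nitropropene, and what is left is a ring-A 1,5-dialdehyde whose carbonyl carbons are C6 and C11; the key step exploits that C9 is α to C11 and that C6 and C11 sit 1,5 across C5–C10–C9. An aminocatalysed Michael/Henry domino joins C9–C8 and C7–C6 in one operation and fixes C9; nitro and hydroxyl are then traded for the 7-ene. C10 stems from a decarboxylative asymmetric allylation, C5 from a cyclic hydroboration (temporary boracycle), C14 from glyceraldehyde; a B-alkyl Suzuki coupling adds the side chain.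

Key step: step 9

Remark: locants C1–C17 are labdane locants (C17 = methyl on C8) and β is the face of the C10 methyl; 1-nitropropan-2-ol and (R)-glyceraldehyde acetonide are taken as commercial.

Step 1
Reactants: 1 2,2,6-trimethylcyclohexan-1-one
Product: 3 prop-2-en-1-yl 2,6,6-trimethylcyclohex-1-en-1-yl carbonate, via lithium enolate 2 (not isolated)
Conditions: LiN(SiMe3)2, TMEDA, THF, 0 °C; then allyl chloroformate, −78 to 23 °C
Reagents that add atoms: allyl chloroformate, C=CCOC(=O)Cl
Why: The ketone has a single enolisable position, and its lithium enolate is O-acylated by the chloroformate (enol carbonate formation), which stores the allyl group for step 2.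

Step 2
Reactants: 3 prop-2-en-1-yl 2,6,6-trimethylcyclohex-1-en-1-yl carbonate
Product: 4 (2R)-2,6,6-trimethyl-2-(prop-2-en-1-yl)cyclohexan-1-one
Conditions: Pd2(dba)3 (2.5 mol %), (R)-t-BuPHOX (6 mol %), THF, 25 °C
Reagents that add atoms: none
Why: Decarboxylative asymmetric allylic alkylation (enantioselective Tsuji allylation) sets the C10 quaternary centre under ligand control, the (R)-ligand being chosen because the (S)-ligand delivers (S)-α-quaternary ketones in this reaction class; any minor enantiomer should be removed later as diastereomers (steps 9 and 18).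

Step 3
Reactants: 4 (2R)-2,6,6-trimethyl-2-(prop-2-en-1-yl)cyclohexan-1-one
Product: 5 (2R)-2,6,6-trimethyl-2-[(1E)-prop-1-en-1-yl]cyclohexan-1-one
Conditions: PdCl2(MeCN)2 (5 mol %), toluene, 80 °C
Reagents that add atoms: none
Why: Metal-hydride olefin isomerisation can move the double bond by one position only, because C10 is quaternary, and should give the (E)-propenyl group.

Step 4
Reactants: 5 (2R)-2,6,6-trimethyl-2-[(1E)-prop-1-en-1-yl]cyclohexan-1-one
Product: 6 (2R)-2-ethenyl-2,6,6-trimethylcyclohexan-1-one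
Conditions: second-generation Grubbs catalyst (5 mol %), ethylene (5 bar), toluene, 60 °C
Reagents that add atoms: ethylene, C=C
Why: Ethenolysis (cross-metathesis with ethylene) clips the terminal methyl carbon as propene and leaves the vinyl group on C10 without touching the stereocentre.

Step 5
Reactants: 6 (2R)-2-ethenyl-2,6,6-trimethylcyclohexan-1-one
Product: 7 (1R)-1-ethenyl-1,3,3-trimethyl-2-methylidenecyclohexane
Conditions: Ph3PCH3Br, KOtBu, toluene, 110 °C
Reagents that add atoms: methyltriphenylphosphonium bromide, C[P+](c1ccccc1)(c1ccccc1)c1ccccc1.[Br-]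
Why: Wittig methylenation under forcing alkoxide conditions suits this hindered ketone, which cannot enolise, and introduces C6 without creating a stereocentre.

Step 6
Reactants: 7 (1R)-1-ethenyl-1,3,3-trimethyl-2-methylidenecyclohexane
Product: 9 [(1S,2R)-2-(2-hydroxyethyl)-2,6,6-trimethylcyclohexyl]methanol, via B-thexyl boracycle 8 (not isolated)
Conditions: thexylborane (from BH3·THF and 2,3-dimethylbut-2-ene), THF, −20 to 23 °C; then NaOH, H2O2, 0 to 40 °C
Reagents that add atoms: hydrogen peroxide, OO
Why: Cyclic hydroboration: the borane adds first to the vinyl group (boron on C11) and the tethered B–H then adds across the exocyclic methylene through a six-membered boracycle, so hydrogen reaches C5 on the side of the C9 arm and away from the axial C4 and C10 methyls, which sets C5 (H trans to the C10 methyl) before oxidation with retention.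

Step 7
Reactants: 9 [(1S,2R)-2-(2-hydroxyethyl)-2,6,6-trimethylcyclohexyl]methanol
Product: 10 (1S,2R)-2,6,6-trimethyl-2-(2-oxoethyl)cyclohexane-1-carbaldehyde
Conditions: (COCl)2, DMSO, CH2Cl2, −78 °C; then i-Pr2NEt, −78 to −30 °C
Reagents that add atoms: none
Why: Swern oxidation activates both hydroxyls before base is added, which avoids lactol and lactone formation, and the cold hindered base should leave the C5 centre α to the new aldehyde unepimerised.

Step 8
Reactants: 11 1-nitropropan-2-ol
Product: 13 (1E)-1-nitroprop-1-ene, via mesylate 12 (not isolated)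
Conditions: MsCl, Et3N, CH2Cl2, 0 °C
Reagents that add atoms: none
Why: Mesylation followed by E1cB elimination of the β-nitro mesylate gives the conjugated (E)-nitroalkene.

Step 9
Reactants: 10 (1S,2R)-2,6,6-trimethyl-2-(2-oxoethyl)cyclohexane-1-carbaldehyde; 13 (1E)-1-nitroprop-1-ene
Product: 15 4-hydroxy-2,5,5,8a-tetramethyl-3-nitrodecahydronaphthalene-1-carbaldehyde (trans-fused; 6α-OH/7β-NO2/8β-CH3/9β-CHO), via nitro dialdehyde 14 (not isolated)
Conditions: (S)-α,α-diphenylprolinol trimethylsilyl ether (20 mol %), THF, 23 °C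
Reagents that add atoms: none
Why: The amine condenses only with the unhindered C11 aldehyde, its enamine adds through C9 to C8 of the nitroalkene (Michael), and the nitronate so formed at C7 attacks the C6 aldehyde (Henry), so that C8–C9 and C6–C7 are made in one operation. The closest known reaction is the diarylprolinol silyl ether-catalysed Michael/Henry domino of pentane-1,5-dial with nitroalkenes, applied here to a ring-fused 1,5-dialdehyde. Ring B closes by 6-exo-trig attack of the C7 nitronate carbon on the C6 carbonyl, in a chair fixed by the trans-diequatorial C6 and C9 arms on ring A. C9 is set by the catalyst, whose diphenyl(silyloxy)methyl group shields one face of the anti (E)-enamine, C8 follows from the synclinal (syn) Michael topology, and C6 and C7 should settle equatorial through the reversible nitro-aldol; C6, C7 and C8 are erased again in steps 10 to 13. The step needs chemoselective enamine formation at C11 and retention of C5, and both are secured by the C6 aldehyde being neopentylic between the quaternary C4 and C10.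

Step 10
Reactants: 15 4-hydroxy-2,5,5,8a-tetramethyl-3-nitrodecahydronaphthalene-1-carbaldehyde (trans-fused; 6α-OH/7β-NO2/8β-CH3/9β-CHO)
Product: 16 2,5,5,8a-tetramethyl-3-nitro-1,2,4a,5,6,7,8,8a-octahydronaphthalene-1-carbaldehyde (C6=C7 nitroalkene; 8β-CH3/9β-CHO)
Conditions: DCC, CuCl (10 mol %), Et2O, 23 °C
Reagents that add atoms: none
Why: Copper-catalysed carbodiimide dehydration of the β-nitro alcohol gives the nitroalkene under neutral conditions, so the C9 centre α to the aldehyde is not exposed to base.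

Step 11
Reactants: 16 2,5,5,8a-tetramethyl-3-nitro-1,2,4a,5,6,7,8,8a-octahydronaphthalene-1-carbaldehyde (C6=C7 nitroalkene; 8β-CH3/9β-CHO)
Product: 17 2,5,5,8a-tetramethyl-3-oxodecahydronaphthalene-1-carbaldehyde (7-ketone; 8β-CH3/9β-CHO)
Conditions: CrCl2, THF/H2O, 23 °C
Reagents that add atoms: water, O
Why: Reductive Nef-type conversion: divalent chromium reduces the conjugated nitroalkene to the imine level and hydrolysis places the carbonyl on C7, the former nitro carbon, which frees C6 as CH2.

Step 12
Reactants: 17 2,5,5,8a-tetramethyl-3-oxodecahydronaphthalene-1-carbaldehyde (7-ketone; 8β-CH3/9β-CHO)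
Product: 18 4-ethenyl-3,4a,8,8-tetramethyloctahydronaphthalen-2(1H)-one (7-ketone; 8β-CH3/9β-vinyl)
Conditions: CH2I2, Zn, Ti(OiPr)4, THF, 23 °C
Reagents that add atoms: diiodomethane, ICI
Why: Takai methylenation with the non-basic gem-dizinc reagent is selective for the aldehyde over the ketone and should not epimerise C9, which is fixed from here on.

Step 13
Reactants: 18 4-ethenyl-3,4a,8,8-tetramethyloctahydronaphthalen-2(1H)-one (7-ketone; 8β-CH3/9β-vinyl)
Product: 19 4-ethenyl-3,4a,8,8-tetramethyl-1,4,4a,5,6,7,8,8a-octahydronaphthalen-2-yl trifluoromethanesulfonate (C7=C8 enol triflate)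
Conditions: Tf2O, 2,6-di-tert-butyl-4-methylpyridine, CH2Cl2, 0 to 23 °C
Reagents that add atoms: triflic anhydride, O=S(=O)(OS(=O)(=O)C(F)(F)F)C(F)(F)F
Why: Enol triflate formation under equilibrating conditions should favour the more substituted C7=C8 enol, which also removes the C8 stereocentre.

Step 14
Reactants: 19 4-ethenyl-3,4a,8,8-tetramethyl-1,4,4a,5,6,7,8,8a-octahydronaphthalen-2-yl trifluoromethanesulfonate (C7=C8 enol triflate)
Product: 20 (4aS,5S,8aS)-5-ethenyl-1,1,4a,6-tetramethyl-1,2,3,4,4a,5,8,8a-octahydronaphthalene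
Conditions: Pd(OAc)2 (5 mol %), PPh3 (10 mol %), HCO2H, n-Bu3N, DMF, 60 °C
Reagents that add atoms: none
Why: Palladium-catalysed formate hydrogenolysis of the enol triflate replaces the triflate by hydrogen at C7 with the double bond kept at C7=C8 and the vinyl group untouched.

Step 15
Reactants: 21 (4R)-2,2-dimethyl-1,3-dioxolane-4-carbaldehyde
Product: 22 (4S)-4-ethynyl-2,2-dimethyl-1,3-dioxolane
Conditions: dimethyl (1-diazo-2-oxopropyl)phosphonate, K2CO3, MeOH, 0 to 23 °C
Reagents that add atoms: dimethyl (1-diazo-2-oxopropyl)phosphonate, CC(=O)C(=[N+]=[N-])P(=O)(OC)OC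
Why: Ohira–Bestmann homologation converts the aldehyde into the terminal alkyne under mild base, which should keep the future C14 centre.

Step 16
Reactants: 22 (4S)-4-ethynyl-2,2-dimethyl-1,3-dioxolane
Product: 23 tributyl{1-[(4R)-2,2-dimethyl-1,3-dioxolan-4-yl]ethenyl}stannane
Conditions: n-Bu3SnH, Mo(CO)3(CNtBu)3 (2 mol %), hydroquinone, THF, 55 °C
Reagents that add atoms: tributyltin hydride, CCCC[SnH](CCCC)CCCC
Why: Molybdenum-catalysed hydrostannation of an alkyne with propargylic oxygen places tin on the internal carbon, the future C13.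

Step 17
Reactants: 23 tributyl{1-[(4R)-2,2-dimethyl-1,3-dioxolan-4-yl]ethenyl}stannane
Product: 24 (4R)-4-(1-iodoethenyl)-2,2-dimethyl-1,3-dioxolane
Conditions: I2, CH2Cl2, 0 °C
Reagents that add atoms: iodine, II
Why: Iododestannylation exchanges tin for iodine at the same vinyl carbon and gives the 2-iodoalkene.

Step 18
Reactants: 20 (4aS,5S,8aS)-5-ethenyl-1,1,4a,6-tetramethyl-1,2,3,4,4a,5,8,8a-octahydronaphthalene; 24 (4R)-4-(1-iodoethenyl)-2,2-dimethyl-1,3-dioxolane
Product: 26 (5S,9S,10S,14S)-14,15-O-isopropylidenelabda-7,13(16)-diene-14,15-diol, via B-alkyl-9-BBN 25 (not isolated)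
Conditions: 9-BBN, THF, 23 °C; then 24, PdCl2(dppf) (5 mol %), K3PO4 (aq), DMF, 50 °C
Reagents that add atoms: none
Why: 9-BBN hydroborates only the monosubstituted vinyl group (boron on C12), and B-alkyl Suzuki–Miyaura coupling with the alkenyl iodide forms C12–C13 together with the 13(16)-methylidene, leaving C7=C8 and C14 untouched.

Step 19
Reactants: 26 (5S,9S,10S,14S)-14,15-O-isopropylidenelabda-7,13(16)-diene-14,15-diol
Product: 27 (5S,9S,10S,14S)-labda-7,13(16)-diene-14,15-diol
Conditions: AcOH/H2O (4:1), 40 °C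
Reagents that add atoms: none
Why: Mild acid hydrolysis of the isopropylidene acetal frees the 14,15-diol and should not isomerise the olefins.

Step 20
Reactants: 27 (5S,9S,10S,14S)-labda-7,13(16)-diene-14,15-diol
Product: 28 (5S,9S,10S,14S)-labda-7,13(16)-diene-14,15-diyl diacetate
Conditions: Ac2O, pyridine, DMAP (cat.), CH2Cl2, 23 °C
Reagents that add atoms: acetic anhydride, CC(=O)OC(C)=O
Why: Nucleophile-catalysed acylation esterifies both hydroxyls with retention at C14 and gives the target.

Compound list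
1 | 2,2,6-trimethylcyclohexan-1-one (racemic) | CC1CCCC(C)(C)C1=O | starting material
2 | lithium 2,6,6-trimethylcyclohex-1-en-1-olate | [Li+].[O-]C1=C(C)CCCC1(C)C | intermediate (not isolated)
3 | prop-2-en-1-yl 2,6,6-trimethylcyclohex-1-en-1-yl carbonate | C=CCOC(=O)OC1=C(C)CCCC1(C)C | intermediate
4 | (2R)-2,6,6-trimethyl-2-(prop-2-en-1-yl)cyclohexan-1-one | C=CC[C@@]1(C)CCCC(C)(C)C1=O | intermediate
5 | (2R)-2,6,6-trimethyl-2-[(1E)-prop-1-en-1-yl]cyclohexan-1-one | C/C=C/[C@@]1(C)CCCC(C)(C)C1=O | intermediate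
6 | (2R)-2-ethenyl-2,6,6-trimethylcyclohexan-1-one | C=C[C@@]1(C)CCCC(C)(C)C1=O | intermediate
7 | (1R)-1-ethenyl-1,3,3-trimethyl-2-methylidenecyclohexane | C=C[C@@]1(C)CCCC(C)(C)C1=C | intermediate
8 | trans-fused 3-(2,3-dimethylbutan-2-yl)-6,10,10-trimethyl-3-borabicyclo[4.4.0]decane (boron on C6 and C11; ring-fusion H trans to the angular methyl) | CC(C)C(C)(C)B1CC[C@@]2(C)CCCC(C)(C)[C@@H]2C1 | intermediate (not isolated)
9 | [(1S,2R)-2-(2-hydroxyethyl)-2,6,6-trimethylcyclohexyl]methanol | OCC[C@@]1(C)CCCC(C)(C)[C@@H]1CO | intermediate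
10 | (1S,2R)-2,6,6-trimethyl-2-(2-oxoethyl)cyclohexane-1-carbaldehyde | O=CC[C@@]1(C)CCCC(C)(C)[C@@H]1C=O | intermediate
11 | 1-nitropropan-2-ol (racemic) | CC(O)C[N+](=O)[O-] | starting material
12 | 1-nitropropan-2-yl methanesulfonate | CC(OS(C)(=O)=O)C[N+](=O)[O-] | intermediate (not isolated)
13 | (1E)-1-nitroprop-1-ene | C/C=C/[N+](=O)[O-] | intermediate
14 | (2S,3R)-2-[(1R,2S)-2-formyl-1,3,3-trimethylcyclohexyl]-3-methyl-4-nitrobutanal | O=C[C@@H]([C@@H](C)C[N+](=O)[O-])[C@@]1(C)CCCC(C)(C)[C@@H]1C=O | intermediate (not isolated)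
15 | 4-hydroxy-2,5,5,8a-tetramethyl-3-nitrodecahydronaphthalene-1-carbaldehyde (trans-fused; 5α-H, 6α-OH, 7β-NO2, 8β-CH3, 9β-CHO, 10β-CH3; C6/C7 drawn as the expected major epimer) | O=C[C@H]1[C@@H](C)[C@@H]([N+](=O)[O-])[C@H](O)[C@H]2C(C)(C)CCC[C@]12C | intermediate
16 | 2,5,5,8a-tetramethyl-3-nitro-1,2,4a,5,6,7,8,8a-octahydronaphthalene-1-carbaldehyde (C6=C7; 5α-H, 8β-CH3, 9β-CHO, 10β-CH3) | O=C[C@H]1[C@@H](C)C([N+](=O)[O-])=C[C@H]2C(C)(C)CCC[C@]12C | intermediate
17 | 2,5,5,8a-tetramethyl-3-oxodecahydronaphthalene-1-carbaldehyde (7-ketone; 5α-H, 8β-CH3 as formed, 9β-CHO, 10β-CH3) | O=C[C@H]1[C@@H](C)C(=O)C[C@H]2C(C)(C)CCC[C@]12C | intermediate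
18 | 4-ethenyl-3,4a,8,8-tetramethyloctahydronaphthalen-2(1H)-one (7-ketone; 5α-H, 8β-CH3 as formed, 9β-vinyl, 10β-CH3) | C=C[C@H]1[C@@H](C)C(=O)C[C@H]2C(C)(C)CCC[C@]12C | intermediate
19 | 4-ethenyl-3,4a,8,8-tetramethyl-1,4,4a,5,6,7,8,8a-octahydronaphthalen-2-yl trifluoromethanesulfonate (5α-H, 9β-vinyl, 10β-CH3) | C=C[C@H]1C(C)=C(OS(=O)(=O)C(F)(F)F)C[C@H]2C(C)(C)CCC[C@]12C | intermediate
20 | (4aS,5S,8aS)-5-ethenyl-1,1,4a,6-tetramethyl-1,2,3,4,4a,5,8,8a-octahydronaphthalene | C=C[C@H]1C(C)=CC[C@H]2C(C)(C)CCC[C@]12C | intermediate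
21 | (4R)-2,2-dimethyl-1,3-dioxolane-4-carbaldehyde | O=C[C@H]1COC(C)(C)O1 | starting material
22 | (4S)-4-ethynyl-2,2-dimethyl-1,3-dioxolane | C#C[C@H]1COC(C)(C)O1 | intermediate
23 | tributyl{1-[(4R)-2,2-dimethyl-1,3-dioxolan-4-yl]ethenyl}stannane | C=C([Sn](CCCC)(CCCC)CCCC)[C@H]1COC(C)(C)O1 | intermediate
24 | (4R)-4-(1-iodoethenyl)-2,2-dimethyl-1,3-dioxolane | C=C(I)[C@H]1COC(C)(C)O1 | intermediate
25 | 9-{2-[(1S,4aS,8aS)-2,5,5,8a-tetramethyl-1,4,4a,5,6,7,8,8a-octahydronaphthalen-1-yl]ethyl}-9-borabicyclo[3.3.1]nonane | C1CC2CCCC(C1)B2CC[C@H]1C(C)=CC[C@H]2C(C)(C)CCC[C@]12C | intermediate (not isolated)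
26 | (5S,9S,10S,14S)-14,15-O-isopropylidenelabda-7,13(16)-diene-14,15-diol | C=C(CC[C@H]1C(C)=CC[C@H]2C(C)(C)CCC[C@]12C)[C@H]1COC(C)(C)O1 | intermediate
27 | (5S,9S,10S,14S)-labda-7,13(16)-diene-14,15-diol | C=C(CC[C@H]1C(C)=CC[C@H]2C(C)(C)CCC[C@]12C)[C@@H](CO)O | intermediate
28 | (5S,9S,10S,14S)-labda-7,13(16)-diene-14,15-diyl diacetate | C=C(CC[C@H]1C(C)=CC[C@H]2C(C)(C)CCC[C@]12C)[C@@H](COC(C)=O)OC(C)=O | target

Total step count: 20. Longest linear sequence: 16 steps (steps 1–7, 9–14 and 18–20); steps 8 and 15–17 are side branches.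

Steps most likely to fail

Step 9. The nitronate may fail to close onto the neopentylic C6 aldehyde, because the chair has to carry the C8 methyl axial and syn to the C10 methyl, so that the open adduct accumulates; the long contact with the amine may also erode C9 by enolisation. Fallback, setting out from 10: the unhindered C11 aldehyde alone is converted (TMSCl, NaI, Et3N, MeCN) into the trimethylsilyl enol ether F1, a Mukaiyama–Michael addition of F1 to 13 (SnCl4, CH2Cl2, −78 °C) gives the open nitro dialdehyde 14 after aqueous work-up, and a separate fluoride-promoted intramolecular nitro-aldol reaction (tetrabutylammonium fluoride, THF, 0 °C) closes ring B to 15, where the route is rejoined. C9 is then under substrate control only, and its epimers would have to be separated at 15.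

Step 13. Enolisation of the 7-ketone toward C6 instead of C8 would give the C6=C7 triflate and, after step 14, the misplaced olefin. Fallback, setting out from 18: NaOMe in MeOH equilibrates C8 to the equatorial 8α-methyl ketone F2, LiBH(s-Bu)3 reduces it from the equatorial side to the axial 7α-alcohol F3, and anti elimination with POCl3 in pyridine, which has the trans-diaxial tertiary 8β-hydrogen available (Zaitsev), gives 20, where the route is rejoined without the triflate.

Step 5. The carbonyl of 6, buried between two quaternary carbons, may not accept the ylide, so that the ketone is returned. Fallback, setting out from 6: MeLi with CeCl3 (THF, −78 °C) adds to the carbonyl to give the tertiary alcohol F4, and Burgess dehydration, for which only the new methyl offers β-hydrogens, gives the exocyclic olefin 7, where the route is rejoined.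

Further compounds
F1 | step 9 | (1S,2R)-2,6,6-trimethyl-2-[2-(trimethylsilyloxy)ethenyl]cyclohexane-1-carbaldehyde | C[Si](C)(C)OC=C[C@@]1(C)CCCC(C)(C)[C@@H]1C=O
F2 | step 13 | 4-ethenyl-3,4a,8,8-tetramethyloctahydronaphthalen-2(1H)-one, 8α-methyl epimer of 18 | C=C[C@H]1[C@H](C)C(=O)C[C@H]2C(C)(C)CCC[C@]12C
F3 | step 13 | 4-ethenyl-3,4a,8,8-tetramethyldecahydronaphthalen-2-ol (7α-OH, 8α-CH3, 9β-vinyl) | C=C[C@H]1[C@H](C)[C@H](O)C[C@H]2C(C)(C)CCC[C@]12C
F4 | step 5 | (2R)-2-ethenyl-1,2,6,6-tetramethylcyclohexan-1-ol (mixture at C1) | C=C[C@@]1(C)CCCC(C)(C)C1(C)O
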